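In the midnight run the substrate fell to 68.4% by 10.0 min while single ring rose to 15.8%, so ring took 0.500 of the substrate lost. From that reading to 60.0 min ring took 0.606, a larger part than before, with less substrate standing. This pattern suggests ring closure following substrate and a competing loss following its square. The ring share at concentration c is then c*/(c*+c). Letting the 30.0 min reading of 0.0955 M stand for that stretch gives c* = 0.147 M, the crossing concentration, where closure and loss run equally fast (a selectivity factor in concentration units). Averaged over a whole charge C, ring comes to (c*/C) ln(1 + C/c*).

| flask | substrate | temperature | remark | time |
|---|---|---|---|---|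
| midnight | 0.25 M | 0 °C | run made earlier |  |
| maple | 0.50 M | 0 °C |  | 20 h |
| cedar | 0.50 M | −20 °C |  | 20 h |

- midnight (time / min: single ring / %, substrate / %): 10.0: 15.8, 68.4; 20.0: 25.8, 50.1; 30.0: 32.4, 38.2; 60.0: 47.2, 16.6; 120: 54.8, 4.7

(readings scatter by 0.5 percentage points)

* the flask that comes out highest in amount of single ring, in percent of the substrate charged, or "all alike" when all lie within 1.5 percentage points (maple / cedar / all alike)
* single ring at the end, in percent of the substrate charged, maple
* single ring at the end, in percent of the substrate charged, cedar

- the analysis behind the earlier runs scatters by 0.5 percentage points, standard deviation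
- the earlier runs do not show what temperature does; that part of a forecast is a guess

Ring closure has a time of about 53.3 min, far shorter than the 20 h of maple. The competing loss, reckoned at maple's charge of 0.50 M, starts faster than closure, with a time of about 15.7 min, so it is the first rung and closure the second. Maple should therefore first reach 43.6% ring. The slower rung is ring decay. From 60.0 min to 120 min ring rose 2.5 percentage points less than the substrate lost should have given. That is a rough figure against a scatter of 0.71 points, but it gives a ring life near 20.6 h, much longer than closure. Over 20 h, 0.379 of the ring survives, so this reckoning puts maple at 16.5%. The readings show no temperature effect, so for cedar it guesses an unchanged crossing concentration and little decay, near 43.6%.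

The forecast names cedar, with 15% for maple and 42% for cedar, and says "The temperature effect is a guess".

Maple gives 19.6% and cedar 18.9%, so the answer is all alike, with cedar 25 points under the guess.

    substrate + open dimer → open trimer (k = 7.70 M⁻¹ h⁻¹, Ea = 61.0 kJ mol⁻¹)
    open dimer → ring dimer (k = 0.0700 h⁻¹, Ea = 93.0 kJ mol⁻¹)
    2 substrate → open dimer (k = 2.40 M⁻¹ h⁻¹, Ea = 59.0 kJ mol⁻¹)
    substrate → single ring (k = 1.10 h⁻¹, Ea = 92.0 kJ mol⁻¹)
    single ring → over-reaction product (k = 0.0430 h⁻¹, Ea = 93.0 kJ mol⁻¹)
    (constants at 0 °C)

Maple's ring is 0.449 of the share reckoned from the crossing concentration. The neighbour is maple with 2.0 M of substrate, at the same time and temperature. There the same crossing concentration gives a share of 19.7%, and maple's surviving part turns that into 8.85%. The neighbour holds 7.78% single ring.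

(The data are simulated for substances that don't exist, and the scatter is random.)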